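## Analysis of the target

The target (34) is built from two cyclohexane rings of the quinic acid type and two (E)-caffeoyl groups; each ring is numbered C1 (quaternary, bearing O1 and the carboxyl carbon C7), C2, C3 (bearing O3), C4 and C5 (the diol carbons) and C6. In ring A, O1 is a free tertiary hydroxyl and C7 is esterified with O1 of ring B, whose own C7 is a free acid, while in both rings O3 carries the caffeoyl ester and O4/O5 form a free cis-diol. There are eight stereocentres, four per ring, arranged identically in both rings: O1, O4 and O5 on one face, C7 and O3 on the other, descriptors 1R,3S,4S,5S. This is the mirror image of the quinate unit of natural chlorogenic acid (1S,3R,4R,5R), so (−)-quinic acid has the wrong handedness and both rings must be made with absolute control from achiral material. The sensitive groups are the two cinnamate esters (acyl migration to O4 under base, a reducible and oxidisable C=C), the air- and base-sensitive catechols, and three ester bonds that forbid any late saponification; an O3 hydroxyl cis to a C7 ester can also lactonise. The hard bond is the central ester, which joins a quaternary, alpha-oxygenated acyl carbon to a tertiary, alpha-carboxylated carbinol oxygen. The strategy rests on C1 of ring B: with its acyloxy oxygen and C7, flanked by the methylenes C2 and C6, it is the alpha-carbon of a 2-acyloxyacrolein joined to a four-carbon diene, C2–C5 being the diene carbons and C6 the acrolein methylene.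

## Retrosynthetic reasoning

**Acid-labile groups last (34 from 33).** The final step removes only acid-labile groups, because 34 tolerates neither base nor hydrogenation. All temporary groups of 33 are therefore acetals or an acid-labile benzylic ester.

**Both caffeoyl esters (33 to 28 and 31).** The two O3–C(acyl) bonds are cut, giving diol 28 and two molecules of protected acid 31 (from caffeic acid 29 through 30, activated as chloride 32). The cut is placed here because the cinnamate alkenes would not survive the iodination and dihydroxylation that build ring B, and because one operation then installs both groups. The forward acylation must reach only the two secondary O3 hydroxyls, which the protecting groups of 28 ensure.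

**Ring B hydroxy ester to lactone (28 and 27 to 25).** The silyl ether on O3 of ring A is restored (27). The free O3 hydroxyl and the ester on C7 of ring B are then retraced, through carboxylate 26, to the gamma-lactone 25, in which one bridge masks both functions. The forward opening must cleave the strained lactone without touching the central ester.

**Oxygen relay in ring B (25 to 21).** The acetonide is removed (24), the C4–O and C5–O bonds are cut to alkene 23, the alkene is traced to iodolactone 22, and the C3–O3 bond is cut to acid 21. Each oxygen is delivered under the control of the one before it: C7 places O3 on its own face, and the lactone bridge then sends O4 and O5 to the opposite face. Nothing but C1 needs external control.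

**Key disconnection (21 and 20 to 19 and 5).** Acid 21 comes from aldehyde 20. In 20 the bonds C1–C2 and C5–C6 of ring B are cut, which gives the 2-acyloxyacrolein 19 and butadiene 5. The cut is made here because the central ester is then already present on a planar carbon, and C1 becomes quaternary only in the ring closure. The symmetric diene leaves no regiochemical or endo/exo question. The forward step must set one stereocentre, C1 of ring B.

**Dienophile (19 to 15 and 1).** 19 is traced to enol ester 18, and the C7(A)–O bond is cut to acid 15 (as chloride 16) and the potassium enolate 17 of ketone 1. The ester is thus made on a flat enolate oxygen, and a thermal retro-[4+2] fragmentation of 18 then unmasks the enal.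

**Ring A acid (15 to 11).** 15 is traced through ester 14, silyl ether 13 and diol ester 12 to lactone 11. The small acetal on O1 keeps the acyl carbon accessible and is lost in the final acid step. The silyl ether on O3 can be removed alone before acylation.

**Ring A core (11 to 4 and 5; 4 to 1).** 11 is traced through 10, 9, 8, 7 and 6 by the same relay as ring B, and 6 is cut into acrolein 4 and butadiene 5. Acrolein 4 comes from 1 through the sodium enolate 2 and the enol ester 3. The same reaction with the same catalyst antipode sets C1 of both rings, and the simple case is run first.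

## Alternatives that were turned down

**Alternative 1: double epoxy-alcohol opening.**
- Disconnection: the two C3–O3 bonds (alkyl–oxygen).
- Forward key step: the bis(epoxy alcohol) A2, with a 3,4-epoxide syn to the free O5 hydroxyl in each ring, would be opened by two molecules of di-O-allylcaffeic acid A3 under the tetravalent titanium alkoxide Ti(OiPr)4. The carboxylate would attack C3 of each chelated epoxy alcohol with inversion and give the penta-allyl compound A1, which is deallylated with the zerovalent palladium complex Pd(PPh3)4.
- For: one step installs both caffeoyl groups and both O4 hydroxyls with the correct trans relationship, and no diol protection is needed. On economy of the endgame it is stronger than the chosen route, which spends steps on acetonides, lactone opening and acylation.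
- Against: the step forms none of the difficult bonds. The central tertiary ester and both rings of the unnatural series must already be present in A2. Carboxylic acids are weak nucleophiles in this opening, the attack must be trans-diaxial in both rings, the alpha-hydroxy ester of ring A offers the metal a competing chelation site, and alkoxide ligands can transesterify the allyl ester.
- Comparison: it is an attractive endgame but not a route to the skeleton. The chosen strategy offers in its place one step that makes the central ester and C1 of ring B together, and a lactone relay with predictable stereochemistry.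

**Alternative 2: Passerini three-component union.**
- Disconnection: C1–C7 of ring B and the central C7(A)–O1(B) bond together.
- Forward key step: the ring A hydroxy acid A7, the ring B cyclohexanone A5 and the convertible isocyanide A6 would combine to the alpha-acyloxy amide A4, whose amide is later converted to the ring B acid.
- For: it joins two complete rings in one step and forms the hindered ester by an intramolecular acyl shift, not by acylating a tertiary alcohol. On convergence it is stronger than the chosen, linear route.
- Against: C1 of ring B would be set by axial or equatorial attack of the isocyanide on a flexible cyclohexanone, with no catalyst control. Ketones and hindered alpha-hydroxy acids are poor Passerini partners. The amide of A4 must be cleaved next to the central ester, under conditions that threaten that ester. A5 and A7 both belong to the unnatural series, so neither is at hand from the chiral pool and both rings would still need a de novo synthesis.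
- Comparison: the chosen strategy offers catalyst control at C1, a carboxyl group reached by a mild aldehyde oxidation, and one ring synthesis used twice.

**Alternative 3: biomimetic aldol.**
- Disconnection: C1–C6 of one ring.
- Forward key step: the diketo ester A9, derived from diethyl L-tartrate A10, would cyclise by an intramolecular enamine aldol reaction of its methyl ketone onto the alpha-keto ester carbonyl. This gives the dehydroquinate-type ketol A8, with C1 set in the ring closure.
- For: A10 has the correct handedness for O3 and O4 of this series, and the step needs no gaseous diene and no chiral catalyst. On raw material and on redox economy within the ring it is as strong as or stronger than the chosen route.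
- Against: A8 is a single ring with a free tertiary hydroxyl, so the central ester would have to be made by acylating that hindered hydroxyl with an equally hindered acid. The C1 configuration depends on the conformational preference of a ring with a trans-fused acetonide. The beta-ketol of A8 is prone to retro-aldol cleavage and dehydration. The C5 ketone needs a stereoselective reduction, and A9 needs two-directional homologation of A10.
- Comparison: it reaches one ring sooner but leaves the dimer problem open. The chosen strategy offers the central ester formed on an enol oxygen before C1 becomes quaternary.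

Key step: step 15

Conventions: TBS = tert-butyldimethylsilyl, MOM = methoxymethyl, PMB = 4-methoxybenzyl; ring numbering as in the analysis. With a ring drawn so that C1 to C6 runs clockwise, O1, O4 and O5 point towards the viewer and C7 and O3 away; the SMILES in the compound list fix the absolute configuration.

Assumption (remark on the chemistry): the (R)-antipode of 1,1'-binaphthyl-2,2'-diamine is taken as the one that gives the 1R adducts 6 and 20. The sense is to be confirmed on 6; if it is the opposite, the (S)-antipode is used in steps 3 and 15 and nothing else changes.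

## Route

Step 1
Reactants: 1 2,2-dimethyl-1,3-dioxan-5-one
Product: 3 2,2-dimethyl-4H-1,3-dioxin-5-yl cyclohexanecarboxylate, via sodium enolate 2 (not isolated)
Conditions: NaN(SiMe3)2, THF, −78 °C; then transfer into cyclohexanecarbonyl chloride (1.3 equiv), THF, −78 → 0 °C
Reagents that add atoms: cyclohexanecarbonyl chloride, O=C(Cl)C1CCCCC1
Why: Trapping of a ketone enolate on oxygen by a hard, unhindered acyl chloride held in excess gives the enol ester; the sodium enolate is sufficient for this easy acylation, and no stereocentre is formed.

Step 2
Reactants: 3 2,2-dimethyl-4H-1,3-dioxin-5-yl cyclohexanecarboxylate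
Product: 4 3-oxoprop-1-en-2-yl cyclohexanecarboxylate (2-(cyclohexanecarbonyloxy)acrolein)
Conditions: toluene, 110 °C, BHT (cat.)
Reagents that add atoms: none
Why: Retro-hetero-Diels–Alder fragmentation of the 4H-1,3-dioxin expels acetone, which distils off, and unmasks the enal.

Step 3
Reactants: 4 3-oxoprop-1-en-2-yl cyclohexanecarboxylate; 5 buta-1,3-diene
Product: 6 (1R)-1-formylcyclohex-3-en-1-yl cyclohexanecarboxylate
Conditions: (R)-1,1'-binaphthyl-2,2'-diamine (10 mol%), HNTf2 (19 mol%), H2O (10 mol%), 5 (excess), EtCN, −40 → −20 °C, sealed vessel
Reagents that add atoms: none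
Why: Enantioselective iminium-catalysed Diels–Alder reaction of a 2-acyloxyacrolein: the primary ammonium salt condenses with the aldehyde, its second ammonium group hydrogen-bonds to the acyloxy carbonyl and the binaphthyl shields one face, so the catalyst sets C1 as R. The symmetric diene excludes regio- and endo/exo isomers, and this run also confirms the sense of induction for the key step.

Step 4
Reactants: 6 (1R)-1-formylcyclohex-3-en-1-yl cyclohexanecarboxylate
Product: 7 (1R)-1-(cyclohexanecarbonyloxy)cyclohex-3-ene-1-carboxylic acid
Conditions: NaClO2, NaH2PO4, 2-methylbut-2-ene, t-BuOH/H2O, 0 °C → rt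
Reagents that add atoms: sodium chlorite, [Na+].[O-]Cl=O
Why: Pinnick oxidation takes the aldehyde to the acid; the scavenger alkene removes hypochlorous acid so the ring alkene is spared, and the quaternary C1 cannot epimerise.

Step 5
Reactants: 7 (1R)-1-(cyclohexanecarbonyloxy)cyclohex-3-ene-1-carboxylic acid
Product: 8 4-iodo-7-oxo-6-oxabicyclo[3.2.1]octan-1-yl cyclohexanecarboxylate (C7→O3 gamma-lactone; iodine on C4 trans to O3)
Conditions: I2, KI, NaHCO3, THF/H2O, 0 °C → rt, dark
Reagents that add atoms: iodine, [I][I]
Why: Iodolactonisation: the carboxylate opens the iodonium ion at C3 from its own face (5-exo, gamma-lactone preferred over delta-lactone), so O3 is cis to C7 and iodine is anti on C4. The anionic carboxylate outcompetes the neutral ester carbonyl on O1, and the rigid product is a likely point to raise enantiomeric purity by crystallisation.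

Step 6
Reactants: 8 4-iodo-7-oxo-6-oxabicyclo[3.2.1]octan-1-yl cyclohexanecarboxylate
Product: 9 7-oxo-6-oxabicyclo[3.2.1]oct-3-en-1-yl cyclohexanecarboxylate (C7→O3 lactone; C4=C5 alkene)
Conditions: DBU, toluene, 90 °C
Reagents that add atoms: none
Why: E2 elimination: the iodide on C4 has an antiperiplanar hydrogen only on C5 (the C3 hydrogen is syn to iodine), so the C4=C5 alkene should form.

Step 7
Reactants: 9 7-oxo-6-oxabicyclo[3.2.1]oct-3-en-1-yl cyclohexanecarboxylate
Product: 10 3,4-dihydroxy-7-oxo-6-oxabicyclo[3.2.1]octan-1-yl cyclohexanecarboxylate (O4 and O5 cis to O1 and trans to O3)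
Conditions: OsO4 (2 mol%), N-methylmorpholine N-oxide, acetone/H2O, rt
Reagents that add atoms: OsO4, O=[Os](=O)(=O)=O; N-methylmorpholine N-oxide, C[N+]1([O-])CCOCC1; water, O
Why: Catalytic OsO4 cis-dihydroxylation; the reagent adds to the face of the C4=C5 alkene opposite to the lactone bridge, which places O4 and O5 cis to O1 and trans to O3.

Step 8
Reactants: 10 3,4-dihydroxy-7-oxo-6-oxabicyclo[3.2.1]octan-1-yl cyclohexanecarboxylate
Product: 11 4,5-O-isopropylidene derivative of 10 (acetonide lactone)
Conditions: 2,2-dimethoxypropane, TsOH·H2O (cat.), acetone, rt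
Reagents that add atoms: 2,2-dimethoxypropane, COC(C)(C)OC
Why: Acid-catalysed acetal exchange; the cis-4,5-diol closes the five-membered acetal and no other hydroxyl is present.

Step 9
Reactants: 11 acetonide lactone
Product: 12 methyl 1,3-dihydroxy-4,5-(isopropylidenedioxy)cyclohexane-1-carboxylate (O1, O4, O5 on one face; C7, O3 on the other)
Conditions: NaOMe (0.3 equiv), MeOH, 0 °C → rt; AcOH quench
Reagents that add atoms: methanol, CO; sodium methoxide, C[O-].[Na+]
Why: Methoxide opens the strained gamma-lactone to the methyl ester and removes the temporary acyl group from O1 by transesterification (the alpha-ester makes O1 a good leaving group). The acetic acid quench in methanol fixes the ester before relactonisation.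

Step 10
Reactants: 12 methyl 1,3-dihydroxy-4,5-(isopropylidenedioxy)cyclohexane-1-carboxylate
Product: 13 3-O-TBS ether of 12
Conditions: TBSCl, imidazole, DMF, rt
Reagents that add atoms: tert-butyldimethylsilyl chloride, CC(C)(C)[Si](C)(C)Cl
Why: Silylation with TBSCl/imidazole is selective for the secondary O3 hydroxyl; the tertiary, electron-poor O1 hydroxyl should not react.

Step 11
Reactants: 13 3-O-TBS ether of 12
Product: 14 methyl 1-(methoxymethoxy)-3-(TBS-oxy)-4,5-(isopropylidenedioxy)cyclohexane-1-carboxylate
Conditions: MOMCl, i-Pr2NEt, Bu4NI (cat.), ClCH2CH2Cl, 60 °C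
Reagents that add atoms: chloromethyl methyl ether, COCCl
Why: Alkylation of the tertiary hydroxyl by the reactive alpha-chloro ether under iodide catalysis; the small acetal keeps the acyl carbon accessible and is removed in the final acid step.

Step 12
Reactants: 14 methyl ester with O1-MOM, O3-TBS and 4,5-acetonide
Product: 15 ring A acid: 1-(methoxymethoxy)-3-(TBS-oxy)-4,5-(isopropylidenedioxy)cyclohexane-1-carboxylic acid
Conditions: LiOH·H2O, THF/MeOH/H2O, rt → 40 °C; then 0.5 M HCl to pH 3–4 at 0 °C
Reagents that add atoms: lithium hydroxide, [Li+].[OH-]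
Why: Saponification of the methyl ester; the silyl ether, the acetals and the quaternary C1 are stable to aqueous base, and the cold, mildly acidic work-up spares the acid-labile groups.

Step 13
Reactants: 15 ring A acid; 1 2,2-dimethyl-1,3-dioxan-5-one
Product: 18 2,2-dimethyl-4H-1,3-dioxin-5-yl ester of 15, via ring A acid chloride 16 (not isolated), via potassium enolate 17 (not isolated)
Conditions: 15, 1-chloro-N,N,2-trimethylprop-1-en-1-amine, CH2Cl2, 0 °C → rt; 1, KN(SiMe3)2, THF, −78 °C; then 16, −78 → 0 °C
Reagents that add atoms: none
Why: The chloroenamine makes the acid chloride without releasing HCl, so TBS, MOM and acetonide survive; the potassium enolate, the most dissociated and most oxygen-reactive of the alkali enolates, is chosen for this hindered chloride and is acylated on oxygen. The acyl carbon is quaternary, so no ketene can form, and the central ester bond is made on a flat enol oxygen and not on a tertiary alkoxide.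

Step 14
Reactants: 18 2,2-dimethyl-4H-1,3-dioxin-5-yl ester of 15
Product: 19 3-oxoprop-1-en-2-yl ester of 15 (2-(ring A acyloxy)acrolein)
Conditions: toluene, 110 °C, BHT (cat.)
Reagents that add atoms: none
Why: Retro-hetero-Diels–Alder fragmentation as in step 2; the neutral thermolysis leaves the silyl ether and both acetals intact.

Step 15
Reactants: 19 2-(ring A acyloxy)acrolein; 5 buta-1,3-diene
Product: 20 (1R)-1-formylcyclohex-3-en-1-yl ester of 15
Conditions: (R)-1,1'-binaphthyl-2,2'-diamine (10 mol%), HNTf2 (19 mol%), H2O (10 mol%), 5 (excess), EtCN, −20 → 0 °C, sealed vessel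
Reagents that add atoms: none
Why: The primary amine of the catalyst condenses with the aldehyde of 19 to an iminium ion, which lowers the LUMO of the enal; butadiene then adds in a concerted, asynchronous, suprafacial [4+2] cycloaddition that forms C1–C2 and C5–C6 of ring B, and hydrolysis of the product iminium by the added water returns the catalyst. The closest known reaction type is the enantioselective Diels–Alder reaction of 2-acyloxyacroleins under chiral primary ammonium catalysis, as used in step 3, together with the thermal cycloaddition of butadiene to 2-acyloxyacrylates. The six-membered carbocycle of ring B is closed by this intermolecular [4+2] cycloaddition, with the central ester already in place on the dienophile. The only new stereocentre, C1 of ring B, is set as R by the catalyst: its second ammonium group hydrogen-bonds to the acyloxy carbonyl and fixes the iminium geometry, and the binaphthyl backbone blocks one face of the dienophile. Only facial selectivity is needed, because the symmetric diene excludes regio- and endo/exo isomers. The catalyst antipode is dictated by the required 1R configuration and is the one used in step 3; the stereocentres of ring A lie five bonds from C1 and should not override it, and any C1 epimer is a diastereomer of 20 that can be separated. The low temperature, the weak anilinium acid and the small amount of water are what the TBS ether, the MOM acetal and the acetonide need to survive.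

Step 16
Reactants: 20 (1R)-1-formylcyclohex-3-en-1-yl ester of 15
Product: 21 (1R)-1-(ring A acyloxy)cyclohex-3-ene-1-carboxylic acid
Conditions: NaClO2, NaH2PO4, 2-methylbut-2-ene, t-BuOH/H2O, 0 °C → rt
Reagents that add atoms: sodium chlorite, [Na+].[O-]Cl=O
Why: Pinnick oxidation as in step 4; the buffered chlorite should leave the silyl ether, the acetals and the ring alkene untouched.

Step 17
Reactants: 21 (1R)-1-(ring A acyloxy)cyclohex-3-ene-1-carboxylic acid
Product: 22 ring B iodolactone (ester of 15 at O1; C7→O3 gamma-lactone; iodine on C4 trans to O3)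
Conditions: I2, KI, NaHCO3, THF/H2O, 0 °C → rt, dark
Reagents that add atoms: iodine, [I][I]
Why: Iodolactonisation as in step 5: the ring B carboxylate closes onto C3 from its own face (5-exo) with iodine anti on C4, so C3 and C4 of ring B are set from C1. The weakly basic medium spares all protecting groups.

Step 18
Reactants: 22 ring B iodolactone
Product: 23 ring B unsaturated lactone (ester of 15 at O1; C7→O3 lactone; C4=C5 alkene)
Conditions: DBU, toluene, 90 °C
Reagents that add atoms: none
Why: E2 elimination as in step 6; only the C5 hydrogen is antiperiplanar to the iodide, and the bridgehead ester has no way to eliminate.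

Step 19
Reactants: 23 ring B unsaturated lactone
Product: 24 ring B diol lactone (O4 and O5 cis to O1 and trans to O3)
Conditions: OsO4 (2 mol%), N-methylmorpholine N-oxide, acetone/H2O, rt
Reagents that add atoms: OsO4, O=[Os](=O)(=O)=O; N-methylmorpholine N-oxide, C[N+]1([O-])CCOCC1; water, O
Why: OsO4 cis-dihydroxylation from the face opposite to the lactone bridge, as in step 7, sets C4 and C5 of ring B with O4 and O5 cis to O1.

Step 20
Reactants: 24 ring B diol lactone
Product: 25 ring B acetonide lactone (4,5-O-isopropylidene derivative of 24)
Conditions: 2,2-dimethoxypropane, PPTS (cat.), CH2Cl2, rt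
Reagents that add atoms: 2,2-dimethoxypropane, COC(C)(C)OC
Why: Acid-catalysed acetal exchange on the cis-diol; the weak acid PPTS should keep the TBS ether and the MOM acetal.

Step 21
Reactants: 25 ring B acetonide lactone
Product: 27 PMB ester of the opened ring B (free O3 hydroxyl on ring B; O3-TBS on ring A), via lithium carboxylate 26 (not isolated)
Conditions: LiOH·H2O (1.1 equiv), THF/H2O, 0 °C; evaporation; 4-methoxybenzyl chloride, Bu4NI (cat.), DMF, rt
Reagents that add atoms: lithium hydroxide, [Li+].[OH-]; 4-methoxybenzyl chloride, COc1ccc(CCl)cc1
Why: Hydroxide opens the strained gamma-lactone much faster than it attacks the central ester, which is flanked by two quaternary carbons. The carboxylate is then alkylated on oxygen (SN2 on the benzylic halide), which does not depend on the hindrance at C7 and frees O3 of ring B.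

Step 22
Reactants: 27 PMB ester with O3-TBS on ring A
Product: 28 diol (free O3 hydroxyls on ring A and ring B)
Conditions: HF·pyridine, pyridine, THF, 0 °C → rt
Reagents that add atoms: none
Why: Fluoride-induced cleavage of the secondary silyl ether under buffered, weakly acidic conditions. These are chosen so that no alkoxide forms on O3 of ring A, which sits cis to the central ester and could otherwise lactonise onto C7.

Step 23
Reactants: 29 caffeic acid
Product: 30 methoxymethyl (E)-3-[3,4-bis(methoxymethoxy)phenyl]prop-2-enoate
Conditions: MOMCl (3.5 equiv), i-Pr2NEt, DMF, 0 °C → rt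
Reagents that add atoms: chloromethyl methyl ether, COCCl
Why: Exhaustive alkylation of the carboxylate and both phenols by the alpha-chloro ether; the alkene geometry is not affected.

Step 24
Reactants: 30 methoxymethyl (E)-3-[3,4-bis(methoxymethoxy)phenyl]prop-2-enoate
Product: 31 (E)-3-[3,4-bis(methoxymethoxy)phenyl]prop-2-enoic acid
Conditions: LiOH·H2O, THF/H2O, rt; then 0.5 M HCl to pH 4 at 0 °C
Reagents that add atoms: lithium hydroxide, [Li+].[OH-]
Why: Saponification of the acetal ester is fast, the aryl MOM ethers are stable to base, and the cold, mildly acidic work-up leaves them in place.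

Step 25
Reactants: 28 diol; 31 (E)-3-[3,4-bis(methoxymethoxy)phenyl]prop-2-enoic acid
Product: 33 fully protected target (both O3 acylated), via protected caffeoyl chloride 32 (not isolated)
Conditions: 31 (3 equiv), 1-chloro-N,N,2-trimethylprop-1-en-1-amine, CH2Cl2, 0 °C; then 28, pyridine, DMAP (cat.), CH2Cl2, 0 °C → rt
Reagents that add atoms: none
Why: Acid chloride formation without HCl, then DMAP-catalysed acylation of the two secondary O3 hydroxyls; every other oxygen is blocked. The weak base at low temperature should keep lactonisation of either hydroxy ester slow.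

Step 26
Reactants: 33 fully protected target
Product: 34 target compound
Conditions: TFA/H2O (9:1), anisole (20 equiv), 0 °C → rt; evaporation; reverse-phase chromatography
Reagents that add atoms: none
Why: One operation hydrolyses two acetonides and five methoxymethyl acetals and cleaves the PMB ester by acidolysis, with the benzylic cation trapped by anisole. The cinnamate esters and the central ester are stable to aqueous trifluoroacetic acid at room temperature, and no base is present, so no acyl migration is expected.

## Compound list

1 | 2,2-dimethyl-1,3-dioxan-5-one | CC1(C)OCC(=O)CO1 | starting material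
2 | sodium 2,2-dimethyl-4H-1,3-dioxin-5-olate (sodium enolate of 1; formed in the flask) | CC1(C)OCC([O-])=CO1.[Na+] | intermediate
3 | 2,2-dimethyl-4H-1,3-dioxin-5-yl cyclohexanecarboxylate | CC1(C)OCC(OC(=O)C2CCCCC2)=CO1 | intermediate
4 | 3-oxoprop-1-en-2-yl cyclohexanecarboxylate | C=C(OC(=O)C1CCCCC1)C=O | intermediate
5 | buta-1,3-diene | C=CC=C | starting material
6 | (1R)-1-formylcyclohex-3-en-1-yl cyclohexanecarboxylate | O=C(O[C@@]1(C=O)CC=CCC1)C2CCCCC2 | intermediate
7 | (1R)-1-(cyclohexanecarbonyloxy)cyclohex-3-ene-1-carboxylic acid | O=C(O[C@@]1(C(=O)O)CC=CCC1)C2CCCCC2 | intermediate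
8 | 4-iodo-7-oxo-6-oxabicyclo[3.2.1]octan-1-yl cyclohexanecarboxylate (iodine trans to lactone oxygen) | O=C(O[C@@]1(C(=O)O3)C[C@H]3[C@@H]([I])CC1)C2CCCCC2 | intermediate
9 | 7-oxo-6-oxabicyclo[3.2.1]oct-3-en-1-yl cyclohexanecarboxylate | O=C(O[C@@]1(C(=O)O3)C[C@H]3C=CC1)C2CCCCC2 | intermediate
10 | 3,4-dihydroxy-7-oxo-6-oxabicyclo[3.2.1]octan-1-yl cyclohexanecarboxylate (diol anti to lactone bridge) | O=C(O[C@@]1(C(=O)O3)C[C@H]3[C@@H](O)[C@@H](O)C1)C2CCCCC2 | intermediate
11 | acetonide of 10 | O=C(O[C@@]1(C(=O)O3)C[C@H]3[C@@H](O4)[C@@H](OC4(C)C)C1)C2CCCCC2 | intermediate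
12 | methyl 1,3-dihydroxy-4,5-(isopropylidenedioxy)cyclohexane-1-carboxylate | O[C@@]1(C(=O)OC)C[C@H](O)[C@@H](O2)[C@@H](OC2(C)C)C1 | intermediate
13 | 3-O-TBS ether of 12 | O[C@@]1(C(=O)OC)C[C@H](O[Si](C)(C)C(C)(C)C)[C@@H](O2)[C@@H](OC2(C)C)C1 | intermediate
14 | 1-O-MOM, 3-O-TBS methyl ester | COCO[C@@]1(C(=O)OC)C[C@H](O[Si](C)(C)C(C)(C)C)[C@@H](O2)[C@@H](OC2(C)C)C1 | intermediate
15 | ring A acid (O1-MOM, O3-TBS, 4,5-acetonide) | COCO[C@@]1(C(=O)O)C[C@H](O[Si](C)(C)C(C)(C)C)[C@@H](O2)[C@@H](OC2(C)C)C1 | intermediate
16 | ring A acid chloride (formed in the flask) | COCO[C@@]1(C(=O)Cl)C[C@H](O[Si](C)(C)C(C)(C)C)[C@@H](O2)[C@@H](OC2(C)C)C1 | intermediate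
17 | potassium 2,2-dimethyl-4H-1,3-dioxin-5-olate (potassium enolate of 1; formed in the flask) | CC1(C)OCC([O-])=CO1.[K+] | intermediate
18 | 2,2-dimethyl-4H-1,3-dioxin-5-yl ester of 15 | COCO[C@@]1(C(=O)OC3=COC(C)(C)OC3)C[C@H](O[Si](C)(C)C(C)(C)C)[C@@H](O2)[C@@H](OC2(C)C)C1 | intermediate
19 | 3-oxoprop-1-en-2-yl ester of 15 (2-(ring A acyloxy)acrolein) | COCO[C@@]1(C(=O)OC(=C)C=O)C[C@H](O[Si](C)(C)C(C)(C)C)[C@@H](O2)[C@@H](OC2(C)C)C1 | intermediate
20 | (1R)-1-formylcyclohex-3-en-1-yl ester of 15 | COCO[C@@]1(C(=O)O[C@@]2(C=O)CC=CCC2)C[C@H](O[Si](C)(C)C(C)(C)C)[C@@H](O3)[C@@H](OC3(C)C)C1 | intermediate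
21 | (1R)-1-(ring A acyloxy)cyclohex-3-ene-1-carboxylic acid | COCO[C@@]1(C(=O)O[C@@]2(C(=O)O)CC=CCC2)C[C@H](O[Si](C)(C)C(C)(C)C)[C@@H](O3)[C@@H](OC3(C)C)C1 | intermediate
22 | ring B iodolactone | COCO[C@@]1(C(=O)O[C@@]2(C(=O)O4)C[C@H]4[C@@H]([I])CC2)C[C@H](O[Si](C)(C)C(C)(C)C)[C@@H](O3)[C@@H](OC3(C)C)C1 | intermediate
23 | ring B unsaturated lactone | COCO[C@@]1(C(=O)O[C@@]2(C(=O)O4)C[C@H]4C=CC2)C[C@H](O[Si](C)(C)C(C)(C)C)[C@@H](O3)[C@@H](OC3(C)C)C1 | intermediate
24 | ring B diol lactone | COCO[C@@]1(C(=O)O[C@@]2(C(=O)O4)C[C@H]4[C@@H](O)[C@@H](O)C2)C[C@H](O[Si](C)(C)C(C)(C)C)[C@@H](O3)[C@@H](OC3(C)C)C1 | intermediate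
25 | ring B acetonide lactone | COCO[C@@]1(C(=O)O[C@@]2(C(=O)O4)C[C@H]4[C@@H](O5)[C@@H](OC5(C)C)C2)C[C@H](O[Si](C)(C)C(C)(C)C)[C@@H](O3)[C@@H](OC3(C)C)C1 | intermediate
26 | lithium carboxylate of the opened ring B (formed in the flask) | COCO[C@@]1(C(=O)O[C@@]2(C(=O)[O-])C[C@H](O)[C@@H](O5)[C@@H](OC5(C)C)C2)C[C@H](O[Si](C)(C)C(C)(C)C)[C@@H](O3)[C@@H](OC3(C)C)C1.[Li+] | intermediate
27 | PMB ester, ring B O3-H free, ring A O3-TBS | COCO[C@@]1(C(=O)O[C@@]2(C(=O)OCc6ccc(OC)cc6)C[C@H](O)[C@@H](O5)[C@@H](OC5(C)C)C2)C[C@H](O[Si](C)(C)C(C)(C)C)[C@@H](O3)[C@@H](OC3(C)C)C1 | intermediate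
28 | diol (both O3-H free) | COCO[C@@]1(C(=O)O[C@@]2(C(=O)OCc6ccc(OC)cc6)C[C@H](O)[C@@H](O5)[C@@H](OC5(C)C)C2)C[C@H](O)[C@@H](O3)[C@@H](OC3(C)C)C1 | intermediate
29 | caffeic acid | O=C(O)/C=C/c1ccc(O)c(O)c1 | starting material
30 | methoxymethyl (E)-3-[3,4-bis(methoxymethoxy)phenyl]prop-2-enoate | COCOC(=O)/C=C/c1ccc(OCOC)c(OCOC)c1 | intermediate
31 | (E)-3-[3,4-bis(methoxymethoxy)phenyl]prop-2-enoic acid | OC(=O)/C=C/c1ccc(OCOC)c(OCOC)c1 | intermediate
32 | (E)-3-[3,4-bis(methoxymethoxy)phenyl]prop-2-enoyl chloride (formed in the flask) | ClC(=O)/C=C/c1ccc(OCOC)c(OCOC)c1 | intermediate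
33 | fully protected target | COCO[C@@]1(C(=O)O[C@@]2(C(=O)OCc6ccc(OC)cc6)C[C@H](OC(=O)/C=C/c7ccc(OCOC)c(OCOC)c7)[C@@H](O5)[C@@H](OC5(C)C)C2)C[C@H](OC(=O)/C=C/c8ccc(OCOC)c(OCOC)c8)[C@@H](O3)[C@@H](OC3(C)C)C1 | intermediate
34 | target compound | O=C(/C=C/c1ccc(O)c(O)c1)O[C@H]1C[C@@](O)(C(=O)O[C@@]2(C(=O)O)C[C@H](OC(=O)/C=C/c3ccc(O)c(O)c3)[C@@H](O)[C@@H](O)C2)C[C@H](O)[C@@H]1O | target

## Step count and least certain steps

Total: 26 steps. Longest linear sequence: 24 steps (from 1 through steps 1–22, 25 and 26). The caffeoyl branch (steps 23 and 24) joins at step 25.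

**Step 15 (key step).** The cycloaddition may be too slow for an unactivated diene and a dienophile with a large acyl group, so that polymerisation of 19 competes. Facial selectivity may be eroded if the MOM or acetonide oxygens of ring A disturb the hydrogen bond between catalyst and acyloxy carbonyl, or if the pairing with ring A is mismatched. The acidic catalyst may also begin to cleave the acetonide.

Fallback, from 19 back to the route at 22: 19 and 5 are heated without catalyst (toluene, 100 °C, sealed vessel, BHT), which should give 20 together with its ring B C1 epimer F1. The mixture is oxidised as in step 16 to 21 and the epimeric acid F2, and iodolactonised as in step 17 to 22 and the diastereomeric iodolactone F3. Because ring A is homochiral these are diastereomers, and the rigid lactones are separated by chromatography or crystallisation; 22 is carried on.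

**Step 3.** Butadiene may react too slowly at the temperature needed for high selectivity, giving incomplete conversion or insufficient enantiomeric purity, which would later show up as diastereomers.

Fallback, from 4 back to the route at 7: 4 and 5 are heated without catalyst to the racemic aldehyde F4, which is oxidised as in step 4 to the racemic acid F5. F5 is resolved by crystallising the salt F6 of its 1R enantiomer with 1-phenylethylamine (as a single enantiomer, whichever makes this salt the less soluble one). Acidification of F6 returns 7.

**Step 13.** The acid chloride may lose its MOM group by attack of the acetal oxygen on the acyl chloride. The hindered acyl carbon may also react so slowly that proton transfer, C-acylation or self-condensation of the enolate take over.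

Fallback, from 15 back to the route at 19, with no attack at the hindered carbonyl: the caesium salt of 15 is alkylated with allyl bromide (Cs2CO3, DMF) to the allyl ester F7. Ozonolysis (O3, CH2Cl2, −78 °C; Me2S) gives the 2-oxoethyl ester F8. Mannich-type alpha-methylenation of F8 (dimethylmethylideneammonium iodide, Et3N, CH2Cl2, rt) gives 19.

**Step 26.** The electron-rich catechol rings may be alkylated by the 4-methoxybenzyl cation or by formaldehyde released from the acetals. Cleavage of the tertiary MOM ether may be incomplete, and acyl migration may set in on prolonged acid exposure.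

Fallback, from 26 back to the route at 34, with the benzylic ester replaced by one removed under neutral conditions: carboxylate 26 is alkylated with allyl bromide in place of the benzylic chloride to the allyl ester F9. HF·pyridine as in step 22 gives the diol F10, and acylation with 32 as in step 25 gives the bis-caffeoyl allyl ester F11. The zerovalent palladium complex Pd(PPh3)4 with morpholine in THF cleaves the allyl ester to the acid F12. Aqueous trifluoroacetic acid, now without any benzylic cation, removes the acetals and gives 34.

## Further compounds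

F1 | step 15 | ring B C1 epimer of 20 ((1S)-1-formylcyclohex-3-en-1-yl ester of 15) | COCO[C@@]1(C(=O)O[C@]2(C=O)CC=CCC2)C[C@H](O[Si](C)(C)C(C)(C)C)[C@@H](O3)[C@@H](OC3(C)C)C1
F2 | step 15 | ring B C1 epimer of 21 | COCO[C@@]1(C(=O)O[C@]2(C(=O)O)CC=CCC2)C[C@H](O[Si](C)(C)C(C)(C)C)[C@@H](O3)[C@@H](OC3(C)C)C1
F3 | step 15 | diastereomer of 22 with mirror-image ring B | COCO[C@@]1(C(=O)O[C@]2(C(=O)O4)C[C@@H]4[C@H]([I])CC2)C[C@H](O[Si](C)(C)C(C)(C)C)[C@@H](O3)[C@@H](OC3(C)C)C1
F4 | step 3 | racemic 1-formylcyclohex-3-en-1-yl cyclohexanecarboxylate | O=CC1(OC(=O)C2CCCCC2)CC=CCC1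
F5 | step 3 | racemic 1-(cyclohexanecarbonyloxy)cyclohex-3-ene-1-carboxylic acid | OC(=O)C1(OC(=O)C2CCCCC2)CC=CCC1
F6 | step 3 | 1-phenylethylammonium salt of 7 (configuration of the amine not encoded in the SMILES) | O=C(O[C@@]1(C(=O)[O-])CC=CCC1)C2CCCCC2.CC([NH3+])c1ccccc1
F7 | step 13 | allyl ester of 15 | COCO[C@@]1(C(=O)OCC=C)C[C@H](O[Si](C)(C)C(C)(C)C)[C@@H](O2)[C@@H](OC2(C)C)C1
F8 | step 13 | 2-oxoethyl ester of 15 | COCO[C@@]1(C(=O)OCC=O)C[C@H](O[Si](C)(C)C(C)(C)C)[C@@H](O2)[C@@H](OC2(C)C)C1
F9 | step 26 | allyl ester analogue of 27 | COCO[C@@]1(C(=O)O[C@@]2(C(=O)OCC=C)C[C@H](O)[C@@H](O5)[C@@H](OC5(C)C)C2)C[C@H](O[Si](C)(C)C(C)(C)C)[C@@H](O3)[C@@H](OC3(C)C)C1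
F10 | step 26 | allyl ester analogue of 28 | COCO[C@@]1(C(=O)O[C@@]2(C(=O)OCC=C)C[C@H](O)[C@@H](O5)[C@@H](OC5(C)C)C2)C[C@H](O)[C@@H](O3)[C@@H](OC3(C)C)C1
F11 | step 26 | allyl ester analogue of 33 | COCO[C@@]1(C(=O)O[C@@]2(C(=O)OCC=C)C[C@H](OC(=O)/C=C/c7ccc(OCOC)c(OCOC)c7)[C@@H](O5)[C@@H](OC5(C)C)C2)C[C@H](OC(=O)/C=C/c8ccc(OCOC)c(OCOC)c8)[C@@H](O3)[C@@H](OC3(C)C)C1
F12 | step 26 | ring B free acid with MOM and acetonide groups in place | COCO[C@@]1(C(=O)O[C@@]2(C(=O)O)C[C@H](OC(=O)/C=C/c7ccc(OCOC)c(OCOC)c7)[C@@H](O5)[C@@H](OC5(C)C)C2)C[C@H](OC(=O)/C=C/c8ccc(OCOC)c(OCOC)c8)[C@@H](O3)[C@@H](OC3(C)C)C1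
A1 | alternative 1 | penta-allyl-protected target | O[C@@]1(C(=O)O[C@@]2(C(=O)OCC=C)C[C@H](OC(=O)/C=C/c3ccc(OCC=C)c(OCC=C)c3)[C@@H](O)[C@@H](O)C2)C[C@H](OC(=O)/C=C/c4ccc(OCC=C)c(OCC=C)c4)[C@@H](O)[C@@H](O)C1
A2 | alternative 1 | bis(3,4-epoxy 5-alcohol) dimer, allyl ester (epoxides syn to O5) | O[C@@]1(C(=O)O[C@@]2(C(=O)OCC=C)C[C@H]3O[C@H]3[C@@H](O)C2)C[C@H]4O[C@H]4[C@@H](O)C1
A3 | alternative 1 | di-O-allylcaffeic acid | OC(=O)/C=C/c1ccc(OCC=C)c(OCC=C)c1
A4 | alternative 2 | diquinate alpha-acyloxy 6-bromopyridin-2-yl amide | O[C@@]1(C(=O)O[C@@]2(C(=O)Nc3cccc(Br)n3)C[C@H](O[Si](C)(C)C(C)(C)C)[C@@H](O4)[C@@H](OC4(C)C)C2)C[C@H](O[Si](C)(C)C(C)(C)C)[C@@H](O5)[C@@H](OC5(C)C)C1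
A5 | alternative 2 | ring B cyclohexanone (3-O-TBS, 4,5-acetonide) | O=C1C[C@H](O[Si](C)(C)C(C)(C)C)[C@@H](O2)[C@@H](OC2(C)C)C1
A6 | alternative 2 | 2-bromo-6-isocyanopyridine | [C-]#[N+]c1cccc(Br)n1
A7 | alternative 2 | ring A hydroxy acid (O1-H free, 3-O-TBS, 4,5-acetonide) | O[C@@]1(C(=O)O)C[C@H](O[Si](C)(C)C(C)(C)C)[C@@H](O2)[C@@H](OC2(C)C)C1
A8 | alternative 3 | dehydroquinate-type aldol, 3,4-acetonide, ethyl ester | O[C@@]1(C(=O)OCC)C[C@H](O2)[C@@H](OC2(C)C)C(=O)C1
A9 | alternative 3 | ethyl 4,5-(isopropylidenedioxy)-2,6-dioxoheptanoate | CCOC(=O)C(=O)C[C@H](O1)[C@@H](OC1(C)C)C(C)=O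
A10 | alternative 3 | diethyl L-tartrate | CCOC(=O)[C@H](O)[C@@H](O)C(=O)OCC
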